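## Structural features

The target is a C2-symmetric 3,3''-biflavanone: two chroman-4-one units (rings A/C and A''/C'') are joined by the single bond C3–C3''. Each unit carries a 4-methoxyphenyl ring B at C2 (C2''), a methoxy group at C5 (C5'') and a free hydroxyl at C7 (C7''). The four stereocentres C2, C3, C3'' and C2'' stand in a row with the configuration 2S,3R,2''S,3''R, which places H2/H3 and H2''/H3'' trans, so the aryl group and the inter-unit bond are both equatorial on each ring C. C3 and C3'' are α to the C4 ketones and epimerise under base. The benzylic O1–C2 bonds are β to those ketones, so base can open ring C to a 2'-hydroxychalcone and erase C2; the C5 methyl ethers peri to the carbonyls are the first a boron halide would cleave. The real difficulty is twofold: the crowded C3–C3'' bond between two stereocentres, and the absolute configuration at C2 and C2'' in a molecule whose three ring A oxygens (O1, O5, O7) must all end up different. Rings A and A'' are acylphloroglucinols: C4a carries the C4 acyl carbon and is flanked by the oxygen-bearing C5 and C8a, with the third oxygen para at C7. This is the pattern of a folded tricarbonyl chain, so C4a–C5 (and C4a''–C5'') can be made by Claisen condensation of a chain stored as a 2-pyrone, and the pyrone C4 oxygen becomes O7, which lets the group that marks O7 be in place before ring A exists.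

## Logic of the disconnections

15 ⇒ 14. The O7–H and O7''–H bonds are replaced by O–benzyl bonds. The free phenols would compete in the methylation and disturb the base-sensitive steps, and benzyl is a mask that comes off without acid or base. The gain is chemoselectivity only. The forward hydrogenolysis must leave the benzylic C2–O1 bonds, the ketones and the four stereocentres untouched.

14 ⇒ 12 (through 13). The O1–C2 and O1''–C2'' bonds are cut. This removes all four stereocentres at once: C2 and C2'' become sp2 arylidene carbons, and C3 and C3'' need no separate control because they follow C2 into the trans arrangement by enolisation. What remains is achiral. The forward step must choose the same face of both arylidene carbons under catalyst control and be stopped before base-induced ring opening erodes the result.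

12 ⇒ 11. The O5–CH3 and O5''–CH3 bonds are cut. This restores the local symmetry of each ring A (two equivalent ortho hydroxyls), so the ring-forming step has no regiochemical question to answer. Methylation is placed before ring closure on purpose: after closure it would be a reaction of a chelated hydroxyl on a base-labile flavanone. The forward step must stop at one methyl group per ring and relies on chelation of the second hydroxyl.

11 ⇒ 9 (through 10). The ring bonds C4a–C5 and C4a''–C5'' are cut and each ring A is unfolded to a tricarbonyl chain held as a 2-pyrone. This trades two penta-substituted benzene rings with three differentiated oxygens for two identical heterocycles derived from 7, and leaves the bis(arylidene) diketone core untouched. The benzyl ether on the pyrone C4 oxygen of 9 is chosen over a free hydroxyl for three reasons: it becomes the O7 benzyl ether of 11 without a late selective alkylation, it lets the pyrone react as a monoanion, and as an enol ether it takes the ester α-carbon out of the fold. The forward step must fold by C-acylation at C4a and must not touch the arylidene carbons.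

9 ⇒ 6 + 8. The bonds C4–C4a and C4''–C4a'' are cut (ketone carbon to pyrone methylene carbon). Both ketones come from one symmetrical diester and the nucleophile is the same on both sides, so the route is two-directional. The forward step needs carbon acylation at the lateral methyl group of 8, 1,2- and not 1,4-attack on 6, and enough anion to absorb the acidity of the product.

8 ⇒ 7. The O–benzyl bond is cut. 7 is a bulk chemical. The forward step must alkylate the C4 oxygen and not C3 or the lactone carbonyl oxygen.

6 ⇒ 5 ⇒ 4 + 1, and 4 ⇒ 3 ⇒ 1 + 2. The two arylidene double bonds (C2=C3 and C2''=C3'' in target numbering) are cut one after the other, with acid/ester interconversions between. The C3–C3'' bond is then the central bond of 2 and never has to be made, and both rings B come from 1. Each forward condensation must give the E alkene (aryl trans to carbonyl), and the second must act on the one remaining methylene of 4.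

## Other disconnections considered

Alternative 1: The cut is at C4–C4a and C4''–C4a''. Rings A would arrive as the aryllithium made from 5-(benzyloxy)-2-bromo-1,3-dimethoxybenzene A3, and the C2–C3–C3''–C2'' chain with both carboxyl carbons as the resolved cis-fused dilactone A2. Double addition would give the keto alcohol A1 or its bis-lactol.
- In its favour: all four sp3 carbons of the core are present in A2 in defined configuration, no asymmetric catalysis is needed, and addition of an aryllithium to a γ-lactone normally stops at the lactol/ketone stage.
- Against it here: A2 must be made as a racemate and resolved, so half the material is lost. A1 is a β-hydroxy ketone that can dehydrate to the bichalcone or cleave by retro-aldol reaction, and either destroys the stored stereochemistry.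
- Also against it: the carbinol carbons of A1 have the configuration opposite to that needed at C2 and C2'' if their oxygens were kept. Ring C must therefore be closed by a ring A phenol displacing the benzylic hydroxyl with inversion (or by ionisation under control from C3). That requires cleaving one of two equivalent ortho methyl ethers per ring with a Lewis acid such as BCl3 beside benzyl ethers.
- Comparison: on control of absolute configuration Alternative 1 is the better plan, since nothing depends on a catalyst-controlled closure, and its key step is mechanistically more routine than a polyketide fold. In step count the two are about equal once resolution, the synthesis of A3, demethylation and closure are counted. The chosen plan is preferred because its stereocentres are created last on a robust achiral intermediate, whereas Alternative 1 must carry four centres through a dehydration-prone intermediate and a substitution at an easily ionised 4-methoxybenzylic carbon.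

Alternative 2: C3–C3'' and a temporary C2–C2'' bond are treated as the two new bonds of a [2+2] photodimer. Chalcone A5 would dimerise head to head under Ru(bpy)3Cl2 sensitisation with Sc(OTf)3 and a chiral pyridine-bis(oxazoline) ligand to the all-trans cyclobutane A4. Single-electron oxidation would then break the electron-rich C2–C2'' bond and the two ortho phenols would capture the benzylic cations.
- In its favour: it is the shortest route, since A5 is one aldol condensation away from an acetophenone. The C3–C3'' bond and both C3 centres are set in one catalytic event, and the acyl-bearing carbons of A4 map directly onto 3R,3''R. C2 and C2'' would then follow by the trans preference, as in the chosen plan, so the two are equal on that point.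
- Against it here: homodimerisation must compete with E/Z isomerisation and head-to-tail pairing. The oxidative opening has no close precedent: a cyclobutane radical cation tends to revert to two alkenes, and the phenols and the flavanone product are themselves oxidisable.
- Comparison: Alternative 2 is better in step economy and in making C3–C3'' with stereocontrol. It is worse in mechanistic certainty, because the step after its key step is speculative, whereas every step after the fold in the chosen plan is of a known type.

Alternative 3: The cut is at O1–C2 and O1''–C2''. The bichalcone A7 (identical with 12) closes twice under a chiral tertiary amine–thiourea to A6 (identical with 14).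
- This is the closure used as step 9 of the chosen plan, so on this step the two plans are equal in every respect, including its weak points: hindered, weakly activated enones and a product that the basic catalyst can reopen.
- The difference is how A7 is reached. Alternative 3 keeps ring A as a preformed aromatic unit, for instance by adding the aryllithium from A3 to 6 and then unmasking one ortho oxygen per ring. That assembly is more routine than the fold and could be a step or two shorter, and on this point Alternative 3 is the better plan.
- Its price is a selective cleavage of one of two equivalent ortho methyl ethers beside benzyl ethers, or a less accessible unsymmetrically protected bromide.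
- The chosen plan reaches the same intermediate with the three ring A oxygens differentiated by construction (O7 benzylated from the pyrone, the two ortho oxygens free and told apart by chelation), at the cost of a less certain ring-forming step.

Key step: step 7

Assumptions and remarks
- Locants follow flavanone usage: C2–C8a for one unit, the same with double primes for the other; the carbons of rings B carry single and triple primes.
- The E,E geometry of 9, 11 and 12 is the one a Stobbe sequence delivers (each aryl trans to its carbonyl), so neither skeleton nor geometry needs correction. Two design points differ from a plan with free pyrone hydroxyls and late protection: the benzyl group is on the pyrone oxygen from step 5, and the C5 oxygens are methylated before rings C are closed.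
- Of the pseudo-enantiomeric quinine- and quinidine-derived thioureas, the one favouring the face that gives 2S is used in step 9.

## Route

Step 1
Reactants: 1 4-methoxybenzaldehyde; 2 diethyl succinate
Product: 3 (3E)-3-(ethoxycarbonyl)-4-(4-methoxyphenyl)but-3-enoic acid
Conditions: 2 (1.5 equiv), NaOEt (1.3 equiv), EtOH, reflux; then 2 M HCl
Reagents that add atoms: none
Why: Stobbe condensation of a succinic diester with a non-enolisable aldehyde; formation of the carboxylate drives it to completion, the aryl group ends trans to the ester carbonyl (E) for steric reasons, and the excess of 2 suppresses a second condensation.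

Step 2
Reactants: 3 (3E)-3-(ethoxycarbonyl)-4-(4-methoxyphenyl)but-3-enoic acid
Product: 4 diethyl (2E)-2-(4-methoxybenzylidene)succinate
Conditions: EtOH, H2SO4 (cat.), reflux
Reagents that add atoms: ethanol, CCO
Why: Fischer esterification of the free acid; the conjugated E alkene is the thermodynamic isomer and is not disturbed by acid.

Step 3
Reactants: 4 diethyl (2E)-2-(4-methoxybenzylidene)succinate; 1 4-methoxybenzaldehyde
Product: 5 (3E)-3-(ethoxycarbonyl)-2-[(E)-4-methoxybenzylidene]-4-(4-methoxyphenyl)but-3-enoic acid
Conditions: 1 (1.2 equiv), NaOEt (1.5 equiv), EtOH, reflux, dark; then 2 M HCl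
Reagents that add atoms: none
Why: Second Stobbe condensation at the only enolisable methylene of 4; the new alkene again forms with aryl trans to carbonyl, giving the E,E diene acid, and exclusion of light avoids E/Z isomerisation of the fulgide-type diene.

Step 4
Reactants: 5 (3E)-3-(ethoxycarbonyl)-2-[(E)-4-methoxybenzylidene]-4-(4-methoxyphenyl)but-3-enoic acid
Product: 6 diethyl (2E,3E)-2,3-bis(4-methoxybenzylidene)succinate
Conditions: EtI (3 equiv), K2CO3, DMF, rt, dark
Reagents that add atoms: iodoethane, CCI
Why: SN2 O-alkylation of the carboxylate under mild base, chosen over acid catalysis so that the hindered, light-sensitive diene acid is esterified at room temperature; any diacid from partial saponification in step 3 is converted into the same diester by the excess of EtI.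

Step 5
Reactants: 7 4-hydroxy-6-methyl-2H-pyran-2-one
Product: 8 4-(benzyloxy)-6-methyl-2H-pyran-2-one
Conditions: BnOH, PPh3, DIAD, THF, 0 °C to rt
Reagents that add atoms: benzyl alcohol, OCc1ccccc1
Why: Mitsunobu etherification of the acidic vinylogous carboxylic acid; alkylation takes place at the C4 oxygen and avoids the C3-benzylation that a benzyl halide with base can cause.

Step 6
Reactants: 8 4-(benzyloxy)-6-methyl-2H-pyran-2-one; 6 diethyl (2E,3E)-2,3-bis(4-methoxybenzylidene)succinate
Product: 9 6,6'-[(3E,4E)-3,4-bis(4-methoxybenzylidene)-2,5-dioxohexane-1,6-diyl]bis[4-(benzyloxy)-2H-pyran-2-one]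
Conditions: 8 (4.4 equiv), LiN(i-Pr)2 (4.4 equiv), THF, −78 °C; add 6, −78 to −20 °C, dark; then 1 M HCl
Reagents that add atoms: none
Why: Claisen-type C-acylation of the laterally lithiated 6-methyl group (a vinylogous ester enolate) by the two non-enolisable ester groups; the second equivalent of anion per ester deprotonates the doubly activated methylene of the product and so protects the new ketones. 1,2-Attack is expected because the arylidene carbons are trisubstituted and deactivated by the 4-methoxyphenyl groups.

Step 7
Reactants: 9 6,6'-[(3E,4E)-3,4-bis(4-methoxybenzylidene)-2,5-dioxohexane-1,6-diyl]bis[4-(benzyloxy)-2H-pyran-2-one]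
Product: 11 (2E,3E)-1,4-bis[4-(benzyloxy)-2,6-dihydroxyphenyl]-2,3-bis(4-methoxybenzylidene)butane-1,4-dione, via ring-opened bis(benzyl ester) 10 (not isolated)
Conditions: Mg(OBn)2 (6 equiv, from n-Bu2Mg and BnOH), BnOH–THF, 60 °C, argon, dark; then cold 1 M HCl
Reagents that add atoms: none
Why: Benzyloxide adds to each lactone carbonyl and the pyrone opens to the magnesium 5,7-diketonate of a 3-benzyloxy-5,7-dioxo-2-enoate, the enol-ether-masked form of a 3,5,7-triketo ester (10). The central carbon of that diketonate, the future C4a, then attacks the ester carbonyl, the future C5, in a Claisen condensation, and loss of benzyloxide followed by enolisation gives the aromatic ring. The closest known reaction type is the magnesium alkoxide-mediated cyclisation of 3,5,7-triketo esters and of the 6-(2-oxoalkyl)-2-pyrones that mask them to acylphloroglucinols. Rings A and A'' each close in the 6-exo-trig mode, helped by the cis enol ether double bond inherited from the pyrone, which holds ester and nucleophile on the same side. No stereocentre is formed. The selectivity needed is C-acylation over the aldol fold to a resorcylate, over O-cyclisation to a 4-pyranone and over Michael addition to the arylidene carbons: the benzyl enol ether removes the ester α-carbon from the active methylenes so that no aldol ring can form, magnesium chelation makes the diketonate react at carbon, and the core carbons are trisubstituted, donor-substituted and carry no enolisable hydrogen. Benzyloxide is used in place of methoxide so that any alkoxy exchange at the enol ether carbon is degenerate and O7 stays benzylated; the cold acidic quench is meant to keep 11 open as the bichalcone.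

Step 8
Reactants: 11 (2E,3E)-1,4-bis[4-(benzyloxy)-2,6-dihydroxyphenyl]-2,3-bis(4-methoxybenzylidene)butane-1,4-dione
Product: 12 (2E,3E)-1,4-bis[4-(benzyloxy)-2-hydroxy-6-methoxyphenyl]-2,3-bis(4-methoxybenzylidene)butane-1,4-dione
Conditions: Me2SO4 (2.1 equiv), K2CO3 (2.2 equiv), acetone, 0 °C to rt, dark
Reagents that add atoms: dimethyl sulfate, COS(=O)(=O)OC
Why: Chelation-controlled mono-O-methylation: in each 2,6-dihydroxyaryl ketone only one hydroxyl can be hydrogen-bonded to the carbonyl, the other is ionised and methylated, and the hydroxyl that remains is then locked in the chelate and resists the weak base. The step stands before ring closure because the same operation on a closed flavanone would need base strong enough to open ring C and erase C2.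

Step 9
Reactants: 12 (2E,3E)-1,4-bis[4-(benzyloxy)-2-hydroxy-6-methoxyphenyl]-2,3-bis(4-methoxybenzylidene)butane-1,4-dione
Product: 14 (2S,3R,2''S,3''R)-7,7''-di-O-benzyl-4',4''',5,5''-tetramethylchamaejasmin, via half-closed flavanone chalcone 13 (not isolated)
Conditions: 9-amino(9-deoxy)epi-quinine- or 9-amino(9-deoxy)epi-quinidine-derived 3,5-bis(trifluoromethyl)phenyl thiourea (20 mol %, one pseudo-enantiomer, selected for the 2S,2''S product), toluene, 0 °C to rt, dark; stopped at full conversion
Reagents that add atoms: none
Why: Intramolecular asymmetric oxa-Michael addition (6-endo-trig) of each ortho phenol to its arylidene carbon under bifunctional base/hydrogen-bond catalysis; the catalyst selects the face at C2 and C2'', while C3 and C3'' are set by protonation of the enolates and settle by enolisation in the 2,3-trans arrangement with both substituents equatorial. Because the same catalyst makes both closures, an error in one of them leads mainly to the separable meso diastereomer and not to the enantiomer.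

Step 10
Reactants: 14 (2S,3R,2''S,3''R)-7,7''-di-O-benzyl-4',4''',5,5''-tetramethylchamaejasmin
Product: 15 (2S,3R,2''S,3''R)-4',4''',5,5''-tetramethylchamaejasmin
Conditions: H2 (1 atm), 10% Pd/C, EtOAc–MeOH, rt
Reagents that add atoms: none
Why: Hydrogenolysis of the two aryl benzyl ethers under neutral conditions, which neither epimerises C3 nor opens ring C; the reaction is stopped after uptake of two equivalents of H2 to spare the benzylic C2–O1 bonds and the aryl ketones.

## Compound list

1 | 4-methoxybenzaldehyde | COc1ccc(C=O)cc1 | starting material
2 | diethyl succinate | CCOC(=O)CCC(=O)OCC | starting material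
3 | (3E)-3-(ethoxycarbonyl)-4-(4-methoxyphenyl)but-3-enoic acid | CCOC(=O)/C(CC(=O)O)=C/c1ccc(OC)cc1 | intermediate
4 | diethyl (2E)-2-(4-methoxybenzylidene)succinate | CCOC(=O)/C(CC(=O)OCC)=C/c1ccc(OC)cc1 | intermediate
5 | (3E)-3-(ethoxycarbonyl)-2-[(E)-4-methoxybenzylidene]-4-(4-methoxyphenyl)but-3-enoic acid | CCOC(=O)/C(=C/c1ccc(OC)cc1)/C(=C\c1ccc(OC)cc1)C(=O)O | intermediate
6 | diethyl (2E,3E)-2,3-bis(4-methoxybenzylidene)succinate | CCOC(=O)/C(=C/c1ccc(OC)cc1)/C(=C\c1ccc(OC)cc1)C(=O)OCC | intermediate
7 | 4-hydroxy-6-methyl-2H-pyran-2-one | Cc1cc(O)cc(=O)o1 | starting material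
8 | 4-(benzyloxy)-6-methyl-2H-pyran-2-one | Cc1cc(OCc2ccccc2)cc(=O)o1 | intermediate
9 | 6,6'-[(3E,4E)-3,4-bis(4-methoxybenzylidene)-2,5-dioxohexane-1,6-diyl]bis[4-(benzyloxy)-2H-pyran-2-one] | O=c1cc(OCc2ccccc2)cc(CC(=O)/C(=C/c2ccc(OC)cc2)/C(=C\c2ccc(OC)cc2)C(=O)Cc2cc(OCc3ccccc3)cc(=O)o2)o1 | intermediate
10 | dibenzyl (2E,14E)-3,14-bis(benzyloxy)-8,9-bis[(E)-4-methoxybenzylidene]-5,7,10,12-tetraoxohexadeca-2,14-dienedioate (present as magnesium enolates, drawn in the keto form) | O=C(OCc1ccccc1)/C=C(OCc1ccccc1)\CC(=O)CC(=O)/C(=C/c1ccc(OC)cc1)/C(=C\c1ccc(OC)cc1)C(=O)CC(=O)C/C(OCc1ccccc1)=C\C(=O)OCc1ccccc1 | intermediate (not isolated)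
11 | (2E,3E)-1,4-bis[4-(benzyloxy)-2,6-dihydroxyphenyl]-2,3-bis(4-methoxybenzylidene)butane-1,4-dione | O=C(c1c(O)cc(OCc2ccccc2)cc1O)/C(=C/c1ccc(OC)cc1)/C(=C\c1ccc(OC)cc1)C(=O)c1c(O)cc(OCc2ccccc2)cc1O | intermediate
12 | (2E,3E)-1,4-bis[4-(benzyloxy)-2-hydroxy-6-methoxyphenyl]-2,3-bis(4-methoxybenzylidene)butane-1,4-dione | O=C(c1c(O)cc(OCc2ccccc2)cc1OC)/C(=C/c1ccc(OC)cc1)/C(=C\c1ccc(OC)cc1)C(=O)c1c(O)cc(OCc2ccccc2)cc1OC | intermediate
13 | (2S,3R)-7-(benzyloxy)-3-[(1E)-3-[4-(benzyloxy)-2-hydroxy-6-methoxyphenyl]-1-(4-methoxyphenyl)-3-oxoprop-1-en-2-yl]-5-methoxy-2-(4-methoxyphenyl)chroman-4-one | COc1ccc([C@H]2Oc3cc(OCc4ccccc4)cc(OC)c3C(=O)[C@@H]2/C(=C\c2ccc(OC)cc2)C(=O)c2c(O)cc(OCc3ccccc3)cc2OC)cc1 | intermediate (not isolated)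
14 | (2S,3R,2''S,3''R)-7,7''-di-O-benzyl-4',4''',5,5''-tetramethylchamaejasmin; (2S,2'S,3R,3'R)-7,7'-bis(benzyloxy)-5,5'-dimethoxy-2,2'-bis(4-methoxyphenyl)-[3,3'-bichromane]-4,4'-dione | COc1ccc([C@H]2Oc3cc(OCc4ccccc4)cc(OC)c3C(=O)[C@@H]2[C@H]2C(=O)c3c(OC)cc(OCc4ccccc4)cc3O[C@@H]2c2ccc(OC)cc2)cc1 | intermediate
15 | (2S,3R,2''S,3''R)-4',4''',5,5''-tetramethylchamaejasmin; (2S,2'S,3R,3'R)-7,7'-dihydroxy-5,5'-dimethoxy-2,2'-bis(4-methoxyphenyl)-[3,3'-bichromane]-4,4'-dione | COc1ccc([C@H]2Oc3cc(O)cc(OC)c3C(=O)[C@@H]2[C@H]2C(=O)c3c(OC)cc(O)cc3O[C@@H]2c2ccc(OC)cc2)cc1 | target

## Step count and least certain steps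

Total: 10 steps. Longest linear sequence: 9 steps (1/2 → 3 → 4 → 5 → 6 → 9 → 11 → 12 → 14 → 15); step 5 is a one-step side branch.

Least certain steps, most uncertain first:

Step 7 (key step). The ring-opened chain may be diverted away from C-acylation. The β-benzyloxy acrylate ester is a weaker acceptor than a β-keto ester, so re-closure to the pyrone, O-cyclisation of the diketonate onto the enol ether carbon (4-pyranone formation) or alkoxide addition to the arylidene carbons may outrun the Claisen closure. Ring C may also close prematurely and without stereocontrol on the magnesium phenoxide. Fallback, setting out from 6 and 7 and returning at 11: 7 (4.4 equiv) is converted into its dianion with LiN(i-Pr)2 (8.8 equiv) in THF at −78 to 0 °C and acylated at the methyl carbon by 6 to give 6,6'-[(3E,4E)-3,4-bis(4-methoxybenzylidene)-2,5-dioxohexane-1,6-diyl]bis(4-hydroxy-2H-pyran-2-one) F1. Mg(OMe)2 in MeOH at reflux, the parent conditions for the Claisen fold of free 4-hydroxy-pyrones, should then give (2E,3E)-2,3-bis(4-methoxybenzylidene)-1,4-bis(2,4,6-trihydroxyphenyl)butane-1,4-dione F2. Its two para hydroxyls, the most acidic and the only unchelated ones, are benzylated with BnBr (2.0 equiv) and K2CO3 in acetone to give 11. The regiochemical task is moved to this last alkylation, which is the price of the fallback.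

Step 9. Facial selectivity may be poor or turnover sluggish, because the enones are α-branched, twisted and deactivated by the 4-methoxyphenyl groups. C2 may also erode by reversible ring opening under the basic catalyst, and the second closure may be mismatched with the centres formed in the first. Fallback, setting out from 12 and returning at 14: both rings are closed without asymmetric induction under thermodynamic control (NaOAc, EtOH, reflux), which should give the 2,3-trans products as the racemate of 14 together with the meso isomer. The racemate is resolved by preparative HPLC on a polysaccharide chiral stationary phase into 14 and its enantiomer, (2R,3S,2''R,3''S)-7,7''-di-O-benzyl-4',4''',5,5''-tetramethylchamaejasmin F3. The meso isomer, (2S,3R,2''R,3''S)-7,7''-di-O-benzyl-4',4''',5,5''-tetramethylisochamaejasmin F4, is removed beforehand by chromatography on silica. F3 and F4 can be re-opened to 12 with KOH in aqueous EtOH and recycled.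

Step 6. Acylation may be incomplete or misdirected: the ester carbonyls are hindered and cross-conjugated, the product consumes a second equivalent of anion, and conjugate addition or attack of the anion on a second pyrone may compete. Fallback, setting out from 6 and returning at 9: 6 is treated with MeNH(OMe)·HCl and i-PrMgCl in THF at −20 °C to give (2E,3E)-N,N'-dimethoxy-2,3-bis(4-methoxybenzylidene)-N,N'-dimethylsuccinamide F5. Lithiated 8 (2.4 equiv; LiN(i-Pr)2, THF, −78 °C) adds to this Weinreb amide to form a chelated tetrahedral intermediate that releases the ketone only on acidic work-up. The product can therefore neither quench the nucleophile nor be attacked twice, and 9 results.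

Step 8. Chemoselectivity may be lost, either by a second methylation within one ring or by base-induced closure of a phenoxide on its arylidene carbon before the chiral catalyst is present. Fallback, setting out from 11 and returning at 12: the order is inverted for this one operation. 11 is closed on purpose (NaOAc, EtOH, reflux) to 7,7''-bis(benzyloxy)-5,5''-dihydroxy-4',4'''-dimethoxy-3,3''-biflavanone F6, a stereoisomer mixture in which one ortho oxygen of each ring is tied up as O1. The single remaining hydroxyl of each ring is methylated (Me2SO4, K2CO3, acetone, reflux) to 7,7''-bis(benzyloxy)-4',4''',5,5''-tetramethoxy-3,3''-biflavanone F7, again a stereoisomer mixture. KOH in aqueous EtOH then re-opens both rings C by E1cB elimination, and cold acidification returns the achiral bichalcone 12, so the stereochemical disorder of F6 and F7 has no consequence.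

## Further compounds

F1 | step 7 | 6,6'-[(3E,4E)-3,4-bis(4-methoxybenzylidene)-2,5-dioxohexane-1,6-diyl]bis(4-hydroxy-2H-pyran-2-one) | O=c1cc(O)cc(CC(=O)/C(=C/c2ccc(OC)cc2)/C(=C\c2ccc(OC)cc2)C(=O)Cc2cc(O)cc(=O)o2)o1
F2 | step 7 | (2E,3E)-2,3-bis(4-methoxybenzylidene)-1,4-bis(2,4,6-trihydroxyphenyl)butane-1,4-dione | O=C(c1c(O)cc(O)cc1O)/C(=C/c1ccc(OC)cc1)/C(=C\c1ccc(OC)cc1)C(=O)c1c(O)cc(O)cc1O
F3 | step 9 | (2R,3S,2''R,3''S)-7,7''-di-O-benzyl-4',4''',5,5''-tetramethylchamaejasmin (enantiomer of 14) | COc1ccc([C@@H]2Oc3cc(OCc4ccccc4)cc(OC)c3C(=O)[C@H]2[C@@H]2C(=O)c3c(OC)cc(OCc4ccccc4)cc3O[C@H]2c2ccc(OC)cc2)cc1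
F4 | step 9 | (2S,3R,2''R,3''S)-7,7''-di-O-benzyl-4',4''',5,5''-tetramethylisochamaejasmin (meso) | COc1ccc([C@H]2Oc3cc(OCc4ccccc4)cc(OC)c3C(=O)[C@@H]2[C@@H]2C(=O)c3c(OC)cc(OCc4ccccc4)cc3O[C@H]2c2ccc(OC)cc2)cc1
F5 | step 6 | (2E,3E)-N,N'-dimethoxy-2,3-bis(4-methoxybenzylidene)-N,N'-dimethylsuccinamide | CON(C)C(=O)/C(=C/c1ccc(OC)cc1)/C(=C\c1ccc(OC)cc1)C(=O)N(C)OC
F6 | step 8 | 7,7''-bis(benzyloxy)-5,5''-dihydroxy-4',4'''-dimethoxy-3,3''-biflavanone (stereoisomer mixture, centres left undefined) | O=C1c2c(O)cc(OCc3ccccc3)cc2OC(c2ccc(OC)cc2)C1C1C(=O)c2c(O)cc(OCc3ccccc3)cc2OC1c1ccc(OC)cc1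
F7 | step 8 | 7,7''-bis(benzyloxy)-4',4''',5,5''-tetramethoxy-3,3''-biflavanone (stereoisomer mixture, centres left undefined) | COc1ccc(C2Oc3cc(OCc4ccccc4)cc(OC)c3C(=O)C2C2C(=O)c3c(OC)cc(OCc4ccccc4)cc3OC2c2ccc(OC)cc2)cc1
A1 | alternative 1 | syn,syn-1,4-bis[4-(benzyloxy)-2,6-dimethoxyphenyl]-2,3-bis[hydroxy(4-methoxyphenyl)methyl]butane-1,4-dione | COc1ccc([C@H](O)[C@H](C(=O)c2c(OC)cc(OCc3ccccc3)cc2OC)[C@@H](C(=O)c2c(OC)cc(OCc3ccccc3)cc2OC)[C@@H](O)c2ccc(OC)cc2)cc1
A2 | alternative 1 | 3,6-bis(4-methoxyphenyl)tetrahydro-1H,3H-furo[3,4-c]furan-1,4-dione (cis-fused, both aryl groups exo, single enantiomer) | COc1ccc([C@@H]2OC(=O)[C@@H]3[C@H]2C(=O)O[C@H]3c2ccc(OC)cc2)cc1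
A3 | alternative 1 | 5-(benzyloxy)-2-bromo-1,3-dimethoxybenzene | COc1cc(OCc2ccccc2)cc(OC)c1Br
A4 | alternative 2 | all-trans-[3,4-bis(4-methoxyphenyl)cyclobutane-1,2-diyl]bis{[4-(benzyloxy)-2-hydroxy-6-methoxyphenyl]methanone} | O=C(c1c(O)cc(OCc2ccccc2)cc1OC)[C@H]1[C@H](c2ccc(OC)cc2)[C@@H](c2ccc(OC)cc2)[C@@H]1C(=O)c1c(O)cc(OCc2ccccc2)cc1OC
A5 | alternative 2 | (2E)-1-[4-(benzyloxy)-2-hydroxy-6-methoxyphenyl]-3-(4-methoxyphenyl)prop-2-en-1-one | COc1ccc(/C=C/C(=O)c2c(O)cc(OCc3ccccc3)cc2OC)cc1
A6 | alternative 3 | (2S,3R,2''S,3''R)-7,7''-di-O-benzyl-4',4''',5,5''-tetramethylchamaejasmin (identical with 14) | COc1ccc([C@H]2Oc3cc(OCc4ccccc4)cc(OC)c3C(=O)[C@@H]2[C@H]2C(=O)c3c(OC)cc(OCc4ccccc4)cc3O[C@@H]2c2ccc(OC)cc2)cc1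
A7 | alternative 3 | (2E,3E)-1,4-bis[4-(benzyloxy)-2-hydroxy-6-methoxyphenyl]-2,3-bis(4-methoxybenzylidene)butane-1,4-dione (identical with 12) | O=C(c1c(O)cc(OCc2ccccc2)cc1OC)/C(=C/c1ccc(OC)cc1)/C(=C\c1ccc(OC)cc1)C(=O)c1c(O)cc(OCc2ccccc2)cc1OC
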